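Remark on the chemistry: atoms carry germacrane numbers (ring C1–C10, lactone carbons C11–C13 with C12 the carbonyl and C13 the methylene, C14 on C10, C15 on C4). The SMILES is read as (4S,5R,7R,8R,9S,10R) with a (2R)-2-methylbutanoate. Pent-1-en-4-yne, 4-methylpent-3-en-1-ol, but-3-en-2-yl acetate and (R)-2-methylbutanoic acid are taken as purchasable. Compound numbers are those of the steps and of the compound list.

## Analysis of the target

The skeleton is a ten-membered carbocycle (C1–C10) bridged by an ether oxygen between C5 and C10, i.e. an 11-oxabicyclo[4.4.1]undecane. It consists of two oxepanes that share C5–O–C10: ring A (O, C5, C6, C7, C8, C9, C10) and ring B (O, C10, C1, C2, C3, C4, C5). An α-methylene-γ-butyrolactone (ring C) is trans-fused to ring A at C7–C8, and C9 carries a (2R)-2-methylbutanoate. Six ring stereocentres are present: the pair C4/C5 (methyl anti to the ether oxygen) and the contiguous tetrad C7/C8/C9/C10, in which O9 is trans to O8 and O8 is trans to C11. C10 is a fully substituted ether carbon whose configuration is tied to C5 across the ring by the bridge. The sensitive groups are the exo-methylene lactone (Michael acceptor), the two esters (acyl shift as soon as a neighbouring hydroxyl is free), the epimerisable α-centre of the side chain, and the tertiary ether (ionisation under strong acid). The difficulty is threefold: three medium rings, a quaternary ether stereocentre, and a lactone junction that must be set trans and in the right sense relative to C9/C10 on a flexible ring. The carbon backbone is a head-to-tail farnesane, and the C7–C8 bond with trans O8/C11 has the same pattern as the citronellal-to-isopulegol ring closure.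

## Retrosynthetic reasoning

**21 ⇒ 18 ⇒ 17 (C12–O8 and the oxidation level of C12).** The unsaturated lactone is the most fragile group, so it is made last. Cutting C12–O8 and lowering C12 to a methyl group leaves the isopropenyl alcohol 17. Forward, this needs only allylic oxidation of the isopropenyl methyl group (to 18) and an oxidative lactonisation through 19 and 20.

**17 ⇒ 16 (C7–C8, the key cut).** In 17 a hydroxyl on C8 sits next to an isopropenyl group on C7, the retron of an intramolecular carbonyl-ene reaction. Cutting C7–C8 opens ring A and the ten-membered carbocycle together and removes two stereocentres. It leaves the monocyclic oxepane 16, whose two arms (an α-acyloxy aldehyde on C10 and a prenyl group on C5) are already cis. This cut was chosen because C7–C8 is the only ring bond whose formation also delivers the lactone carbons in the right place. The forward reaction must close a seven-membered ring across the oxepane with trans O8/C11 and with the correct face of the aldehyde relative to C9.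

**16 ⇒ 15 ⇒ 13 + 14 ⇒ 12 (functional group steps).** The aldehyde comes from a primary silyl ether that is oxidised directly. The side-chain ester is put on C9 before the key step, so the final acyl group serves as the only protection of O9 and no late selective acylation between O8 and O9 is needed.

**12 ⇒ 11 (O–C10).** The tertiary ether bond is cut so that O5 becomes the nucleophile and C10 an epoxide carbon. Forward, an exo opening at the tertiary carbon closes ring B with inversion at C10 and leaves O9 on C9 with retention. Both C9 and C10 are thus written into one epoxide, and the cis relation of the two arms follows from the stereospecific opening.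

**11 ⇒ 10 ⇒ 5 + 9 (C2–C3).** The three unfunctionalised methylenes of ring B are the natural place to join two halves. Cross-metathesis of two terminal alkenes followed by saturation of the new 1,2-disubstituted alkene forms C2–C3 without touching a stereocentre.

**5 ⇒ 4 ⇒ 1 and 9 ⇒ 6 + 7.** The epoxy alcohol 5 comes from the (E)-allylic alcohol 4 by a titanium–tartrate epoxidation. Alcohol 4 comes from the enyne 1 by methyl-metalation of the alkyne (through 2 and 3) and one-carbon homologation. The anti methyl/hydroxyl pair C4/C5 of 9 comes from a catalytic anti-crotylation of the homoprenyl alcohol 6 with the crotyl donor 7 through the transient aldehyde 8. This step also brings the prenyl arm that becomes C6, C7, C11, C12 and C13.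

## Alternatives that were turned down

**Alternative 1:** the textbook, biomimetic cut of the ether bond O–C10 on the intact ten-membered ring. The forward key step is an acid-catalysed transannular opening of the (4S,5R,7R,8R,9S,10S)-9,10-epoxy-5-hydroxygermacr-11(13)-en-12,8-olide A1 by its C5 hydroxyl. The step itself is stereospecific. It was turned down because A1 must first be closed as a ten-membered ring from an open chain that lacks a rigidifying ring alkene, which costs entropy and favours cyclic dimers. The C5 carbinol and the face of the 9,10-epoxide would then be set on a flexible macrocycle, and the C5 hydroxyl needs its own protecting group until the end. That is more steps, with the stereochemical risk spread over several of them instead of one.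

**Alternative 2:** an anionic oxy-Cope ring expansion. C5–C10 is treated as a former ring bond and C7–C8 as the new σ-bond. The cyclohexanol A2, (1S,2R,6S)-1-[(1E)-3-methylbuta-1,3-dienyl]-2-[(E)-2-(4-methoxybenzyloxy)ethenyl]-2,6-dimethylcyclohexan-1-ol, would give under KH/18-crown-6 the (9E)-cyclodecenone A3 (C5 ketone, 8-OPMB, 7-isopropenyl). A chair transition state sets C7/C8 trans and the alkene E; reduction, epoxidation and transannular etherification would follow. This is attractive, because a six-membered ring becomes the ten-membered ring with two stereocentres in one step. It was turned down because A2 needs an enantioenriched quaternary carbon with defined relative configuration to the epimerisable C4 centre, a geometrically pure (E)-enol ether and an (E)-dienyl metal, roughly seven steps before the key step. After it, C5 and the epoxide face would still be set by substrate control on the macrocycle, and the 1,5-diene in A3 can equilibrate by Cope rearrangement to a divinylcyclohexane.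

**Alternative 3:** the same C7–C8 cut, made as a metal-mediated allylation with the complete acrylate arm. The bromo ester A4, methyl (2Z)-2-(bromomethyl)-4-[(2R,3S,7R)-7-{(1R)-1-[(2R)-2-methylbutanoyloxy]-2-oxoethyl}-3,7-dimethyloxepan-2-yl]but-2-enoate, would be cyclised with CrCl2 or indium and lactonise directly. It was turned down on mechanistic grounds. A 2-alkoxycarbonyl allylmetal prefers the geometry with C6 cis to the CH2–metal group (trans to the ester). In the closed six-membered transition state that geometry places C6 axial and leads to the cis-lactone. The arm also costs three to four extra steps (aldehyde, Morita–Baylis–Hillman adduct, bromide) and cannot be carried through the hydrogenation that joins the halves.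

Key step: step 10

## Forward route

Step 1
Reactants: 1 pent-1-en-4-yne
Product: 4 (2E)-3-methylhexa-2,5-dien-1-ol, via alkenyldimethylalane 2 (not isolated), via lithium alkenylalanate 3 (not isolated)
Conditions: AlMe3 (2 equiv), Cp2ZrCl2 (0.25 equiv), CH2Cl2, 0 °C to rt; then n-BuLi, THF/hexane, −78 °C; (CH2O)n, rt; aq. NH4Cl
Reagents that add atoms: trimethylaluminium C[Al](C)C; paraformaldehyde (as formaldehyde) C=O
Why: Negishi zirconium-catalysed carboalumination adds methyl and aluminium syn across the alkyne (methyl to the internal carbon), so the chain ends trans to the carbinol carbon (E); the isolated alkene does not react, and the alanate adds to formaldehyde with retention of alkene geometry.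

Step 2
Reactants: 4 (2E)-3-methylhexa-2,5-dien-1-ol
Product: 5 [(2S,3S)-3-methyl-3-(prop-2-en-1-yl)oxiran-2-yl]methanol
Conditions: Ti(OiPr)4 (5 mol%), diethyl L-(+)-tartrate (6 mol%), tBuOOH (2 equiv), 4 Å MS, CH2Cl2, −20 °C
Reagents that add atoms: tert-butyl hydroperoxide CC(C)(C)OO
Why: Sharpless asymmetric epoxidation of a geraniol-type (E)-allylic alcohol; the L-(+)-tartrate complex delivers oxygen to the face that gives the (2S,3S)-epoxide (future C9 and C10), and the terminal alkene, which is not allylic to the hydroxyl, stays untouched.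

Step 3
Reactants: 6 4-methylpent-3-en-1-ol; 7 but-3-en-2-yl acetate (racemic)
Product: 9 (3S,4R)-3,7-dimethylocta-1,6-dien-4-ol, via 4-methylpent-3-enal 8 (not isolated)
Conditions: [Ir(cod)Cl]2 (2.5 mol%), (S)-SEGPHOS (5 mol%), 4-cyano-3-nitrobenzoic acid (10 mol%), Cs2CO3 (20 mol%), THF, 90 °C, sealed tube
Reagents that add atoms: none
Why: Krische transfer-hydrogenative crotylation: the cyclometallated iridium benzoate dehydrogenates 6 to 8 and adds the (E)-σ-crotyl iridium species through a closed chair, which gives the anti pair; the (S)-ligand is chosen for the carbinol face that corresponds to 5R in the target, so C4 (S) and C5 (R) are set together.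

Step 4
Reactants: 5 [(2S,3S)-3-methyl-3-(prop-2-en-1-yl)oxiran-2-yl]methanol; 9 (3S,4R)-3,7-dimethylocta-1,6-dien-4-ol
Product: 10 [(2S,3S)-3-[(2E,4S,5R)-5-hydroxy-4,8-dimethylnona-2,7-dien-1-yl]-3-methyloxiran-2-yl]methanol
Conditions: second-generation Grubbs catalyst RuCl2(H2IMes)(PCy3)(=CHPh) (5 mol%), 5 (2.5 equiv), CH2Cl2, 40 °C
Reagents that add atoms: none
Why: Olefin cross-metathesis between the unhindered allyl group of 5 (used in excess) and the allylically branched vinyl group of 9 forms C2=C3; the trisubstituted prenyl alkene is too hindered to compete, and E/Z composition is irrelevant because the alkene is reduced next.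

Step 5
Reactants: 10 [(2S,3S)-3-[(2E,4S,5R)-5-hydroxy-4,8-dimethylnona-2,7-dien-1-yl]-3-methyloxiran-2-yl]methanol
Product: 11 [(2S,3S)-3-[(4S,5R)-5-hydroxy-4,8-dimethylnon-7-en-1-yl]-3-methyloxiran-2-yl]methanol
Conditions: H2 (1 atm), RhCl(PPh3)3 (5 mol%), benzene/EtOH 1:1, rt
Reagents that add atoms: none
Why: Homogeneous hydrogenation with RhCl(PPh3)3 reduces the 1,2-disubstituted alkene far faster than the trisubstituted prenyl alkene and does not open the epoxide; no stereocentre is involved.

Step 6
Reactants: 11 [(2S,3S)-3-[(4S,5R)-5-hydroxy-4,8-dimethylnon-7-en-1-yl]-3-methyloxiran-2-yl]methanol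
Product: 12 (1S)-1-[(2R,6S,7R)-2,6-dimethyl-7-(3-methylbut-2-en-1-yl)oxepan-2-yl]ethane-1,2-diol
Conditions: camphorsulfonic acid (10 mol%), CH2Cl2 (0.01 M), 0 °C to rt
Reagents that add atoms: none
Why: Acid-catalysed intramolecular opening of a 2,3-epoxy alcohol by the C5 hydroxyl in the 7-exo-tet mode at the tertiary carbon, which is favoured electronically (tertiary, remote from the hydroxymethyl group); inversion at C10 gives 10R, O9 stays on C9 with retention, and ring B forms with the two arms cis.

Step 7
Reactants: 12 (1S)-1-[(2R,6S,7R)-2,6-dimethyl-7-(3-methylbut-2-en-1-yl)oxepan-2-yl]ethane-1,2-diol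
Product: 13 (1S)-1-[(2R,6S,7R)-2,6-dimethyl-7-(3-methylbut-2-en-1-yl)oxepan-2-yl]-2-[(triethylsilyl)oxy]ethan-1-ol
Conditions: Et3SiCl (1.05 equiv), imidazole, CH2Cl2, −78 to −40 °C
Reagents that add atoms: chlorotriethylsilane CC[Si](Cl)(CC)CC
Why: Selective silylation of the primary hydroxyl; the secondary hydroxyl on C9 is flanked by the quaternary C10 and reacts much more slowly at low temperature.

Step 8
Reactants: 13 (1S)-1-[(2R,6S,7R)-2,6-dimethyl-7-(3-methylbut-2-en-1-yl)oxepan-2-yl]-2-[(triethylsilyl)oxy]ethan-1-ol; 14 (2R)-2-methylbutanoic acid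
Product: 15 (1S)-1-[(2R,6S,7R)-2,6-dimethyl-7-(3-methylbut-2-en-1-yl)oxepan-2-yl]-2-[(triethylsilyl)oxy]ethyl (2R)-2-methylbutanoate
Conditions: DCC (1.5 equiv), DMAP (0.2 equiv), CH2Cl2, 0 °C to rt
Reagents that add atoms: none
Why: Steglich esterification of the hindered secondary alcohol; a low DMAP loading and low temperature keep the α-centre of the acid from epimerising, and the natural ester now protects O9 for the rest of the route.

Step 9
Reactants: 15 (1S)-1-[(2R,6S,7R)-2,6-dimethyl-7-(3-methylbut-2-en-1-yl)oxepan-2-yl]-2-[(triethylsilyl)oxy]ethyl (2R)-2-methylbutanoate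
Product: 16 (1R)-1-[(2R,6S,7R)-2,6-dimethyl-7-(3-methylbut-2-en-1-yl)oxepan-2-yl]-2-oxoethyl (2R)-2-methylbutanoate
Conditions: (COCl)2 (4 equiv), DMSO (8 equiv), CH2Cl2, −78 °C, then −35 °C for 30 min; Et3N, −78 to 0 °C
Reagents that add atoms: none
Why: Swern conditions oxidise a primary triethylsilyl ether directly to the aldehyde (the activated sulfonium species takes the silyl group from oxygen), which avoids a free hydroxyl next to the C9 ester and thus acyl migration; the descriptor at C9 changes only because CHO outranks C10, and the aldehyde is used at once.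

Step 10
Reactants: 16 (1R)-1-[(2R,6S,7R)-2,6-dimethyl-7-(3-methylbut-2-en-1-yl)oxepan-2-yl]-2-oxoethyl (2R)-2-methylbutanoate
Product: 17 (1R,2S,3R,4R,6R,7S)-3-hydroxy-1,7-dimethyl-4-(prop-1-en-2-yl)-11-oxabicyclo[4.4.1]undecan-2-yl (2R)-2-methylbutanoate
Conditions: Me2AlCl (1.5 equiv), CH2Cl2 (0.005 M), −78 to −40 °C; aq. Rochelle salt
Reagents that add atoms: none
Why: Me2AlCl binds the aldehyde oxygen, the C7=C11 π-bond attacks C8 through its proximal carbon, and an allylic hydrogen of a C11 methyl group passes to the aluminium-bound oxygen in a six-membered array (asynchronous carbonyl-ene reaction), which leaves the C8 hydroxyl and the isopropenyl group. The closest known reaction type is the Lewis-acid cyclisation of citronellal to isopulegol and its seven-ring counterparts used for hydroazulenes. Ring A (O, C5, C6, C7, C8, C9, C10) closes as a seven-membered ring, exo with respect to both the C8=O and the C7=C11 bond (7-exo-trig at the aldehyde), and the same bond completes the ten-membered carbocycle C1–C10. C8 is controlled by C9: the alkene approaches antiperiplanar to the C9–O(acyl) bond (Felkin–Anh polar arrangement), and of the two such arrangements the one with the bulky O–Al group equatorial on the forming twist-chair, away from quaternary C10, gives 8R. C7 is controlled by the ene geometry: the CMe2 terminus lies equatorial and gauche to the oxygen, as hydrogen transfer requires, which puts C11 trans to O8 (7R), the isopulegol relationship. The step needs ring closure to beat oligomerisation and chloride capture; the cis arms on the oxepane (fixed in step 6), high dilution and low temperature provide for that.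

Step 11
Reactants: 17 (1R,2S,3R,4R,6R,7S)-3-hydroxy-1,7-dimethyl-4-(prop-1-en-2-yl)-11-oxabicyclo[4.4.1]undecan-2-yl (2R)-2-methylbutanoate
Product: 18 (1R,2S,3R,4R,6R,7S)-3-hydroxy-4-(3-hydroxyprop-1-en-2-yl)-1,7-dimethyl-11-oxabicyclo[4.4.1]undecan-2-yl (2R)-2-methylbutanoate
Conditions: SeO2 (0.5 equiv), tBuOOH (3 equiv), CH2Cl2, rt
Reagents that add atoms: selenium dioxide (oxygen carrier, regenerated) O=[Se]=O; tert-butyl hydroperoxide CC(C)(C)OO
Why: Allylic oxidation by an ene reaction with SeO2 followed by a 2,3-sigmatropic shift; on a 1,1-disubstituted alkene the methyl group is oxidised in preference to the allylic methine C7, and this is the only alkene left in the molecule.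

Step 12
Reactants: 18 (1R,2S,3R,4R,6R,7S)-3-hydroxy-4-(3-hydroxyprop-1-en-2-yl)-1,7-dimethyl-11-oxabicyclo[4.4.1]undecan-2-yl (2R)-2-methylbutanoate
Product: 21 (4S,5R,7R,8R,9S,10R)-5,10-epoxy-9-[(2R)-2-methylbutanoyloxy]germacr-11(13)-en-12,8-olide (CNP0136059.1), via hydroxy enal 19 (not isolated), via lactol 20 (not isolated)
Conditions: TEMPO (0.2 equiv), PhI(OAc)2 (3 equiv), CH2Cl2, rt
Reagents that add atoms: none
Why: Oxoammonium oxidation takes the primary allylic alcohol to the enal, the C8 hydroxyl closes the five-membered lactol, and a second oxidation gives the lactone (oxidative lactonisation of a 1,4-diol); the secondary C8 hydroxyl is oxidised far more slowly than it is trapped, and no stereocentre is touched.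

## Compound list

1 | pent-1-en-4-yne | C=CCC#C | starting material
2 | dimethyl[(1E)-2-methylpenta-1,4-dien-1-yl]alane | C=CC/C(C)=C/[Al](C)C | intermediate (not isolated)
3 | lithium butyl(dimethyl)[(1E)-2-methylpenta-1,4-dien-1-yl]alanate | [Li+].C=CC/C(C)=C/[Al-](C)(C)CCCC | intermediate (not isolated)
4 | (2E)-3-methylhexa-2,5-dien-1-ol | C=CC/C(C)=C/CO | intermediate
5 | [(2S,3S)-3-methyl-3-(prop-2-en-1-yl)oxiran-2-yl]methanol | OC[C@@H]1O[C@@]1(C)CC=C | intermediate
6 | 4-methylpent-3-en-1-ol | CC(C)=CCCO | starting material
7 | but-3-en-2-yl acetate (racemic) | CC(OC(C)=O)C=C | starting material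
8 | 4-methylpent-3-enal | CC(C)=CCC=O | intermediate (not isolated)
9 | (3S,4R)-3,7-dimethylocta-1,6-dien-4-ol | C=C[C@H](C)[C@H](O)CC=C(C)C | intermediate
10 | [(2S,3S)-3-[(2E,4S,5R)-5-hydroxy-4,8-dimethylnona-2,7-dien-1-yl]-3-methyloxiran-2-yl]methanol | OC[C@@H]1O[C@@]1(C)C/C=C/[C@H](C)[C@H](O)CC=C(C)C | intermediate
11 | [(2S,3S)-3-[(4S,5R)-5-hydroxy-4,8-dimethylnon-7-en-1-yl]-3-methyloxiran-2-yl]methanol | OC[C@@H]1O[C@@]1(C)CCC[C@H](C)[C@H](O)CC=C(C)C | intermediate
12 | (1S)-1-[(2R,6S,7R)-2,6-dimethyl-7-(3-methylbut-2-en-1-yl)oxepan-2-yl]ethane-1,2-diol | CC(C)=CC[C@H]1O[C@](C)(CCC[C@@H]1C)[C@@H](O)CO | intermediate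
13 | (1S)-1-[(2R,6S,7R)-2,6-dimethyl-7-(3-methylbut-2-en-1-yl)oxepan-2-yl]-2-[(triethylsilyl)oxy]ethan-1-ol | CC(C)=CC[C@H]1O[C@](C)(CCC[C@@H]1C)[C@@H](O)CO[Si](CC)(CC)CC | intermediate
14 | (2R)-2-methylbutanoic acid | CC[C@@H](C)C(=O)O | starting material
15 | (1S)-1-[(2R,6S,7R)-2,6-dimethyl-7-(3-methylbut-2-en-1-yl)oxepan-2-yl]-2-[(triethylsilyl)oxy]ethyl (2R)-2-methylbutanoate | CC(C)=CC[C@H]1O[C@](C)(CCC[C@@H]1C)[C@@H](OC(=O)[C@H](C)CC)CO[Si](CC)(CC)CC | intermediate
16 | (1R)-1-[(2R,6S,7R)-2,6-dimethyl-7-(3-methylbut-2-en-1-yl)oxepan-2-yl]-2-oxoethyl (2R)-2-methylbutanoate | CC(C)=CC[C@H]1O[C@](C)(CCC[C@@H]1C)[C@@H](OC(=O)[C@H](C)CC)C=O | intermediate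
17 | (1R,2S,3R,4R,6R,7S)-3-hydroxy-1,7-dimethyl-4-(prop-1-en-2-yl)-11-oxabicyclo[4.4.1]undecan-2-yl (2R)-2-methylbutanoate | C=C(C)[C@H]1C[C@H]2O[C@](C)(CCC[C@@H]2C)[C@@H](OC(=O)[C@H](C)CC)[C@@H]1O | intermediate
18 | (1R,2S,3R,4R,6R,7S)-3-hydroxy-4-(3-hydroxyprop-1-en-2-yl)-1,7-dimethyl-11-oxabicyclo[4.4.1]undecan-2-yl (2R)-2-methylbutanoate | C=C(CO)[C@H]1C[C@H]2O[C@](C)(CCC[C@@H]2C)[C@@H](OC(=O)[C@H](C)CC)[C@@H]1O | intermediate
19 | (1R,2S,3R,4R,6R,7S)-3-hydroxy-1,7-dimethyl-4-(3-oxoprop-1-en-2-yl)-11-oxabicyclo[4.4.1]undecan-2-yl (2R)-2-methylbutanoate | C=C(C=O)[C@H]1C[C@H]2O[C@](C)(CCC[C@@H]2C)[C@@H](OC(=O)[C@H](C)CC)[C@@H]1O | intermediate (not isolated)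
20 | lactol of 19 (O8 closed onto C12; both anomers at C12) | C=C1C(O)O[C@@H]2[C@@H]1C[C@H]1O[C@](C)(CCC[C@@H]1C)[C@H]2OC(=O)[C@H](C)CC | intermediate (not isolated)
21 | (4S,5R,7R,8R,9S,10R)-5,10-epoxy-9-[(2R)-2-methylbutanoyloxy]germacr-11(13)-en-12,8-olide (CNP0136059.1) | C=C1C(=O)O[C@@H]2[C@@H]1C[C@H]1O[C@](C)(CCC[C@@H]1C)[C@H]2OC(=O)[C@H](C)CC | target

## Step count and risk

Total: 12 steps. Longest linear sequence: 11 steps (steps 1, 2 and 4–12 from pent-1-en-4-yne); step 3 is a one-step branch.

**Step 10 (key step).** The most likely failure is poor facial selectivity at C8, because the transition state with the O–Al group equatorial must win over the one with it axial, which would give the C8 epimer and a cis-lactone. A slow seven-ring closure would in addition allow chloride capture of the developing C11 cation, loss of a proton to the isopropylidene isomer, or acyl shift from O9 to the aluminium alkoxide on O8. Fallback, from 15 back to 17: SeO2/tBuOOH oxidises the (E)-methyl group of the prenyl arm to the allylic alcohol F1; CBr4/PPh3 gives the allylic bromide F2; Swern oxidation as in step 9 gives the bromo aldehyde F3; CrCl2 in THF at high dilution then forms C7–C8 by a Nozaki–Hiyama–Kishi allylation through the γ-carbon. Without an ester on the allyl unit the allylchromium reacts through the chair with both ring bonds equatorial (anti), and the product is 17.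

**Step 6.** Ionisation at the tertiary C10 may outrun the seven-ring closure, which leads to hydride or alkyl shift to a carbonyl compound, to elimination to allylic diols, or to intermolecular opening. Fallback, from 5 and 9 back to 12 (replacing steps 4–6): Ti(OiPr)4-mediated opening of epoxy alcohol 5 at its tertiary C3 by an excess of alcohol 9 gives the open-chain ether F4 with the same inversion; ring-closing metathesis of its allyl and vinyl groups with the second-generation Grubbs catalyst gives the oxepene F5; hydrogenation with H2/RhCl(PPh3)3 gives 12.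

**Step 3.** The iridium hydride may isomerise the transient β,γ-unsaturated aldehyde into conjugation before C–C bond formation, and the anti selectivity may erode at 90 °C. Fallback, from 6 back to 9: Dess–Martin oxidation to 8, isolated cold, then Brown crotylboration at −78 °C with the (E)-crotylborane made from (−)-B-methoxydiisopinocampheylborane, (E)-but-2-ene, n-BuLi/KOtBu and BF3·OEt2, followed by NaOH/H2O2; this gives the same (3S,4R) anti isomer under stoichiometric reagent control.

**Step 11.** Oxidation may stall at mixtures of alcohol and aldehyde, attack the allylic methine C7, or be accompanied by acyl shift between O9 and O8 under the mildly acidic conditions. Fallback, from 17 back to 19: ene-type chlorination with Ca(OCl)2/CO2 in CH2Cl2/H2O gives the allylic chloride F6; oxidation with N-methylmorpholine N-oxide in MeCN (Ganem oxidation) gives enal 19, which closes to 20 and is oxidised as in step 12.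

## Further compounds

F1 | step 10 | (1S)-1-[(2R,6S,7R)-7-[(2E)-4-hydroxy-3-methylbut-2-en-1-yl]-2,6-dimethyloxepan-2-yl]-2-[(triethylsilyl)oxy]ethyl (2R)-2-methylbutanoate | OC/C(C)=C/C[C@H]1O[C@](C)(CCC[C@@H]1C)[C@@H](OC(=O)[C@H](C)CC)CO[Si](CC)(CC)CC
F2 | step 10 | (1S)-1-[(2R,6S,7R)-7-[(2E)-4-bromo-3-methylbut-2-en-1-yl]-2,6-dimethyloxepan-2-yl]-2-[(triethylsilyl)oxy]ethyl (2R)-2-methylbutanoate | BrC/C(C)=C/C[C@H]1O[C@](C)(CCC[C@@H]1C)[C@@H](OC(=O)[C@H](C)CC)CO[Si](CC)(CC)CC
F3 | step 10 | (1R)-1-[(2R,6S,7R)-7-[(2E)-4-bromo-3-methylbut-2-en-1-yl]-2,6-dimethyloxepan-2-yl]-2-oxoethyl (2R)-2-methylbutanoate | BrC/C(C)=C/C[C@H]1O[C@](C)(CCC[C@@H]1C)[C@@H](OC(=O)[C@H](C)CC)C=O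
F4 | step 6 | (2S,3R)-3-{[(3S,4R)-3,7-dimethylocta-1,6-dien-4-yl]oxy}-3-methylhex-5-ene-1,2-diol | C=CC[C@@](C)(O[C@H](CC=C(C)C)[C@@H](C)C=C)[C@@H](O)CO
F5 | step 6 | (1S)-1-[(2R,6S,7R)-2,6-dimethyl-7-(3-methylbut-2-en-1-yl)-2,3,6,7-tetrahydrooxepin-2-yl]ethane-1,2-diol (ring alkene Z) | CC(C)=CC[C@H]1O[C@](C)(CC=C[C@@H]1C)[C@@H](O)CO
F0 | step 3 | none | none
F6 | step 11 | (1R,2S,3R,4R,6R,7S)-4-(3-chloroprop-1-en-2-yl)-3-hydroxy-1,7-dimethyl-11-oxabicyclo[4.4.1]undecan-2-yl (2R)-2-methylbutanoate | C=C(CCl)[C@H]1C[C@H]2O[C@](C)(CCC[C@@H]2C)[C@@H](OC(=O)[C@H](C)CC)[C@@H]1O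
A1 | alternative 1 | (4S,5R,7R,8R,9S,10S)-9,10-epoxy-5-hydroxygermacr-11(13)-en-12,8-olide | C=C1C(=O)O[C@@H]2[C@@H]1C[C@@H](O)[C@@H](C)CCC[C@]3(C)O[C@@H]23
A2 | alternative 2 | (1S,2R,6S)-1-[(1E)-3-methylbuta-1,3-dien-1-yl]-2-{(E)-2-[(4-methoxybenzyl)oxy]ethenyl}-2,6-dimethylcyclohexan-1-ol | C=C(C)/C=C/[C@@]1(O)[C@@H](C)CCC[C@]1(C)/C=C/OCc1ccc(OC)cc1
A3 | alternative 2 | (9E)-8-[(4-methoxybenzyl)oxy]germacra-9,11-dien-5-one with the target configuration at C4, C7 and C8 | C=C(C)[C@H]1CC(=O)[C@@H](C)CCC/C(C)=C/[C@@H]1OCc1ccc(OC)cc1
A4 | alternative 3 | methyl (2Z)-2-(bromomethyl)-4-[(2R,3S,7R)-7-{(1R)-1-[(2R)-2-methylbutanoyloxy]-2-oxoethyl}-3,7-dimethyloxepan-2-yl]but-2-enoate | BrC/C(C(=O)OC)=C\C[C@H]1O[C@](C)(CCC[C@@H]1C)[C@@H](OC(=O)[C@H](C)CC)C=O
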